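The readings stem from a simulated flask for substances that don't exist.

- If the exchange favoured neither side, fresh over spent carrier would equal salt left over spent salt, and at 5.0% conversion the flask's carrier would stand 85.2% fresh; doubled salt would make that 92.2%, a factor of 1.08. I took starting material plus fresh carrier as the step that makes product, so at equal conversion a factor on the rate is a factor on fresh carrier.

| flask | starting material | salt in the second phase | spent carrier | remark | volume of the second phase over the first |
|---|---|---|---|---|---|
| Monday's | 28 mM | 24 mM | 3 mM | run made earlier |  |
| Friday's | 44 mM | 24 mM | 3 mM | run made earlier |  |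
| flask | 20 mM | 24.0 mM | 3.0 mM |  | 0.25 |

| run | time / min | product / % | starting material / % |
|---|---|---|---|
| Monday's | 20.0 | 53.0 | 45.6 |
| Monday's | 40.0 | 67.1 | 32.4 |
| Monday's | 60.0 | 71.1 | 29.1 |
| Monday's | 80.0 | 74.0 | 24.3 |
| Monday's | 90.0 | 76.4 | 24.0 |
| Monday's | 120 | 79.9 | 21.4 |
| Friday's | 20.0 | 43.7 | 57.3 |
| Friday's | 40.0 | 50.5 | 50.0 |
| Friday's | 60.0 | 51.3 | 47.7 |
| Friday's | 80.0 | 52.8 | 46.1 |
| Friday's | 90.0 | 52.5 | 45.7 |
| Friday's | 120 | 55.3 | 45.3 |

(readings scatter by 1 percentage point)

- in the second phase: salt in the second phase, spent salt in the second phase; everything else is in the first
- charges count per volume of the first phase; a concentration in a rate is the amount of a species over the volume of its own phase; every rate counts per litre of the first phase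
- the numbers in the tables scatter with a standard deviation of 1 percentage point
- steps that have been proposed: spent carrier + salt in the second phase <-> fresh carrier + spent salt in the second phase; starting material + fresh carrier -> product + spent carrier; 2 fresh carrier <-> resting dimer
- the earlier runs hold the two phases in the same ratio of volumes as the flask asked about
- no earlier run changes the charge of spent carrier; that part of a forecast is a guess
- no earlier run changes the charge of salt in the second phase; that part of a forecast is a guess

1. factor on the rate of making product when 5.0% of the starting material are converted if salt in the second phase is charged twice over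
2. factor on the rate when 5.0% of the starting material are converted if spent carrier is charged at 0.30 mM instead

- But was the exchange even? Monday's run lost starting material at 0.0393 min⁻¹ in its first window and 0.00512 min⁻¹ in its last, while salt left over salt used fell from 2.23 to 0.135.
- Reading the loss as following the fresh fraction, I got a balance factor (fresh over spent carrier, divided by salt left over spent salt) of 0.594, not one. The late drop is 7.7 percentage points against a scatter of 1 point, so this is a rough reading.
- With it, the fresh share, the fraction of the flask's carrier standing fresh at 5.0% conversion, came to 78.5%. Doubled salt gave 87.9%, a factor of 1.12.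
- At 0.30 mM of spent carrier the share was 91.4%, a rate factor of 0.116. My objection was the proposed resting dimer, which this reckoning omits, while Monday's and Friday's runs both held 3 mM of spent carrier; I held that factor as a low estimate.
- The forecast gave 1.15 and 0.17, noting “Any dimer at 3 mM would raise this”.
- The flask gave 1.12 for doubled salt and 0.153 for the smaller carrier charge.

    spent carrier + salt in the second phase ⇌ fresh carrier + spent salt in the second phase (K = 0.300, k = 170 L mol⁻¹ min⁻¹)
    starting material + fresh carrier → product + spent carrier (k = 50.0 L mol⁻¹ min⁻¹)
    2 fresh carrier ⇌ resting dimer, settled at all times (K = 150 L mol⁻¹)

- At 0.156 h in the flask, fresh carrier fell back 36 times faster than it went on to product, with a half-life of 1.2 min by the path to product against 0.070 min for spent carrier by the forward exchange alone; the exchange stood near balance, a pre-equilibrium. At 5.0% conversion the flask with 0.30 mM of spent carrier held 76.3% of its catalyst as fresh carrier, against my 91.4%, and 5.24% as resting dimer; dividing that fresh carrier by 0.153 puts the fresh share at 3.0 mM of spent carrier at 49.9%, against my 78.5%.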